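Thursday's run, the one earlier flask, loses solid substrate down to 72% by 0.500 h, and target climbs later, as catalyst accumulates.

| flask | solid substrate | catalyst | temperature | remark | time |
|---|---|---|---|---|---|
| Thursday's | 0.055 M | 1 mM (in portions, 3) | 20 °C | run made earlier; portions every 1.5 h |  |
| larch | 0.015 M | 2.0 mM | 20 °C | everything together at the start | 15 h |
| elm | 0.050 M | 1.0 mM (in portions, 3) | 20 °C | the portions of catalyst follow each other after 1.5 h, the first at the start | 15 h |

Thursday's run (percent of the solid substrate charged)

| time / h | target / % | solid substrate / % |
|---|---|---|
| 0.250 | 2 | 78 |
| 0.333 | 3 | 75 |
| 0.500 | 0 | 72 |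
| 0.833 | 4 | 67 |
| 1.33 | 6 | 66 |
| 2.00 | 14 | 57 |
| 3.00 | 22 | 42 |

(readings scatter by 1.5 percentage points)

- given per volume of solution although it is solid: solid substrate
- steps thought possible: solid substrate <-> starting material; starting material + catalyst <-> isomer of the product + catalyst; starting material + catalyst <-> target + catalyst
- at the start none of the solid substrate is in solution
- what has only dissolved of solid substrate counts as not reacted
- no earlier run changes the charge of catalyst; that part of a forecast is a guess

1. which one finishes higher in amount of target, in percent of the solid substrate charged ("neither" within 2 percentage points) (larch / elm / neither)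
2. amount of target at the end, in percent of the solid substrate charged, larch
3. amount of target at the end, in percent of the solid substrate charged, elm

My reckoning reads that early loss as about 15.4 mM of starting material in solution. Between 2.00 h and 3.00 h, with two portions in, target gains 4.40 mM h⁻¹. Assuming proportion to catalyst, a guess for any other charge, the whole 1 mM gives 1.62 h, the target half-life: the time for starting material to halve by its forward step to target.

Larch, with 2.0 mM, gets 0.809 h, so its 15 h holds 18.5 target half-lives. Going round once more for elm, whose half-life with its whole charge in is 1.62 h: the solid at the last portion, taken as Thursday's 42%, clears in about 3.18 h, which leaves 5.45 target half-lives. I therefore expect both flasks to finish level; this reckoning gives no height.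

The forecast says neither, with larch at 72% (58% to 85%) and elm at 70.5% (48% to 84%): “Both should therefore end near the selectivity limit”. Those heights are what first order to completion through Thursday's last reading gives.

The flasks give neither: larch 51.7%, elm 51.5%.

    solid substrate ⇌ starting material, rate k1*(cs1 - [starting material]) while solid is left; crystals form when [starting material] > cs1 (solubility = 13.0 mM, k = 0.00360 s⁻¹)
    starting material + catalyst ⇌ isomer of the product + catalyst, rate k2*[starting material]*[catalyst] forward; the back reaction follows from the equilibrium constant (K = 1.80, k = 0.170 L mol⁻¹ s⁻¹, Ea = 50.0 kJ mol⁻¹, ΔH = 13.0 kJ mol⁻¹)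
    starting material + catalyst ⇌ target + catalyst, rate k3*[starting material]*[catalyst] forward; the back reaction follows from the equilibrium constant (K = 3.00, k = 0.210 L mol⁻¹ s⁻¹, Ea = 53.0 kJ mol⁻¹, ΔH = −24.0 kJ mol⁻¹)
    (constants at 20 °C)

In larch the relaxation half-life of starting material and target by their step alone, both ways together, is 0.344 h at 15.0 h, short against the 15 h of the run, and under this thermodynamic control, with 18.5 target half-lives reckoned, target stands at 51.6% at 7.50 h and 51.7% at 15.0 h. Elm, with its 5.45 target half-lives reckoned after clearing, holds 0% solid substrate and 49.8% target at 7.50 h, then 51.5% target at 15.0 h, against a share of 51.7% from the equilibrium constants.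

The readings were computed with constants of no real substance, noise included.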